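The route rests on cutting the benzylic CH2–aryl bond at C4 of the tetrahydrofuran ring (O1, C2 aryl-bearing, C3, C4, C5) together with the ring bond C3–C4. It exploits two features. C3 bears a CH2–O arm, the signature of a β-oxygenated radical born from a terminal epoxide, and O1–C5–C4–CH2 is a latent allyl ether. In one nickel/titanocene co-catalysed reductive cascade, an acyclic epoxy allyl ether and 4-bromoveratrole should undergo epoxide opening, 5-exo ring closure and aryl capture of the exocyclic CH2 radical. This builds the ring, sets C3 and C4 from the single C2 stereocenter and frees the primary alcohol. A Mitsunobu reaction with angelic acid then gives leoligin.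

Key step: step 4

Assumption: the kinetic resolution in step 2 is taken to follow the standard Sharpless mnemonic for secondary allylic alcohols, so that D-(−)-tartrate consumes the (S)-enantiomer of 2.

Step 1
Reactants: 1 3,4-dimethoxybenzaldehyde (veratraldehyde)
Product: 2 rac-1-(3,4-dimethoxyphenyl)prop-2-en-1-ol
Conditions: vinylMgBr (1.2 equiv), THF, 0 °C; then sat. aq. NH4Cl
Reagents that add atoms: vinylmagnesium bromide, C=C[Mg]Br
Why: Grignard 1,2-addition to an aromatic aldehyde, in which the carbinol stereocenter forms as a racemate that step 2 resolves.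

Step 2
Reactants: 2 rac-1-(3,4-dimethoxyphenyl)prop-2-en-1-ol
Product: 3 (R)-(3,4-dimethoxyphenyl)[(S)-oxiran-2-yl]methanol (erythro epoxy alcohol)
Conditions: Ti(OiPr)4 (0.2 equiv), D-(−)-diisopropyl tartrate (0.24 equiv), t-BuOOH (0.45 equiv, anhydrous), 4 Å molecular sieves, CH2Cl2, −20 °C
Reagents that add atoms: tert-butyl hydroperoxide, CC(C)(C)OO
Why: Sharpless asymmetric epoxidation run as a kinetic resolution, in which D-(−)-DIPT should epoxidise the (S)-enantiomer of 2 faster and with the usual erythro preference, so that stopping below half conversion gives 3 with the carbinol configuration that becomes C2 of the target while the (R)-alcohol stays behind.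

Step 3
Reactants: 3 (R)-(3,4-dimethoxyphenyl)[(S)-oxiran-2-yl]methanol
Product: 4 (S)-2-[(R)-(allyloxy)(3,4-dimethoxyphenyl)methyl]oxirane
Conditions: allyl bromide (1.5 equiv), n-Bu4NI (cat.), then NaH (1.1 equiv) added last, THF/DMF, −10 to 0 °C
Reagents that add atoms: allyl bromide, C=CCBr
Why: Williamson etherification with a reactive allylic halide, in which forming the alkoxide cold and in the presence of the halide should outrun Payne rearrangement and no stereocenter is touched.

Step 4
Reactants: 4 (S)-2-[(R)-(allyloxy)(3,4-dimethoxyphenyl)methyl]oxirane; 5 4-bromo-1,2-dimethoxybenzene (4-bromoveratrole)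
Product: 6 [(2S,3R,4R)-4-(3,4-dimethoxybenzyl)-2-(3,4-dimethoxyphenyl)tetrahydrofuran-3-yl]methanol (lariciresinol dimethyl ether)
Conditions: NiCl2(dme) (10 mol %), 2,2'-bipyridine (10 mol %), Cp2TiCl2 (10 mol %), Mn powder (3 equiv), Et3N·HCl (1.5 equiv), 5 (1.5 equiv), DMPU, rt, slow addition of 4
Reagents that add atoms: none
Why: Proposed new method: Cp2TiCl, formed from Cp2TiCl2 and Mn, should open the terminal epoxide of 4 by single-electron transfer to the secondary β-titanoxy radical at the future C3, this radical closes the tetrahydrofuran ring in the 5-exo-trig mode onto the allyl ether alkene (new C3–C4 bond), and the primary C4–CH2 radical so formed is captured by the aryl nickel bromide complex that arises from 5 and zerovalent nickel, after which reductive elimination from trivalent nickel makes the CH2–aryl bond. The closest known reaction types are the nickel/titanocene co-catalysed reductive arylation of epoxides with aryl bromides, the Nugent–RajanBabu epoxide–alkene radical cyclisation and the nickel-catalysed reductive cyclisation–arylation of alkene-tethered alkyl halides, so only their merger in one flask is new. C3 and C4 are both set in the ring closure under control of the C2 stereocenter through a chair-like Beckwith–Houk transition state with the C2 aryl group pseudo-equatorial, in which the CH2O[Ti] arm on the planar radical carbon turns away from the aryl group (2,3-trans) and the alkene terminus lies on the side of that arm (3,4-cis, 2,4-trans), while the epoxide stereocenter is erased and does not matter. The step needs ring closure to outrun arylation or reduction of the secondary radical, which the fast unimolecular closure of a 3-oxahex-5-enyl radical against bimolecular capture by catalysts kept dilute through slow addition of 4 should secure. It also needs nickel to win the primary radical from Cp2TiCl, whose capture would end in protonolysis to a C4 methyl group, and an excess of 5, a titanium loading no higher than that of nickel and a solvent that donates hydrogen poorly should favour this. Et3N·HCl releases the product alcohol from titanium and Mn turns over both catalysts.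

Step 5
Reactants: 6 [(2S,3R,4R)-4-(3,4-dimethoxybenzyl)-2-(3,4-dimethoxyphenyl)tetrahydrofuran-3-yl]methanol; 7 angelic acid, (Z)-2-methylbut-2-enoic acid
Product: 8 leoligin, [(2S,3R,4R)-4-(3,4-dimethoxybenzyl)-2-(3,4-dimethoxyphenyl)tetrahydrofuran-3-yl]methyl (Z)-2-methylbut-2-enoate
Conditions: PPh3 (1.5 equiv), DIAD (1.5 equiv), 7 (1.5 equiv), THF, 0 °C to rt
Reagents that add atoms: none
Why: Mitsunobu esterification activates the primary alcohol and not the acid, so the angelate acts only as a carboxylate nucleophile and its Z-alkene should not isomerise to the tiglate, while the reacting CH2 is not stereogenic and C2, C3 and C4 stay untouched.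

Compound list
1 | 3,4-dimethoxybenzaldehyde (veratraldehyde) | COc1ccc(C=O)cc1OC | starting material
2 | rac-1-(3,4-dimethoxyphenyl)prop-2-en-1-ol | OC(C=C)c1ccc(OC)c(OC)c1 | intermediate
3 | (R)-(3,4-dimethoxyphenyl)[(S)-oxiran-2-yl]methanol | O[C@@H]([C@@H]1CO1)c1ccc(OC)c(OC)c1 | intermediate
4 | (S)-2-[(R)-(allyloxy)(3,4-dimethoxyphenyl)methyl]oxirane | C=CCO[C@@H]([C@@H]1CO1)c1ccc(OC)c(OC)c1 | intermediate
5 | 4-bromo-1,2-dimethoxybenzene (4-bromoveratrole) | COc1ccc(Br)cc1OC | starting material
6 | [(2S,3R,4R)-4-(3,4-dimethoxybenzyl)-2-(3,4-dimethoxyphenyl)tetrahydrofuran-3-yl]methanol | OC[C@H]1[C@@H](Cc2ccc(OC)c(OC)c2)CO[C@@H]1c1ccc(OC)c(OC)c1 | intermediate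
7 | angelic acid, (Z)-2-methylbut-2-enoic acid | C/C=C(/C)C(=O)O | starting material
8 | leoligin | C/C=C(/C)C(=O)OC[C@H]1[C@@H](Cc2ccc(OC)c(OC)c2)CO[C@@H]1c1ccc(OC)c(OC)c1 | target

Total step count: 5. Longest linear sequence: 5 steps (1 → 2 → 3 → 4 → 6 → 8).

Steps most likely to fail

Step 4.
- What may go wrong: nickel or Cp2TiCl may capture the secondary radical before ring closure. The cyclised radical may be lost to titanium capture and protonolysis. Halide may open the epoxide at its terminal carbon. Facial selectivity in the 5-exo closure may be modest.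
- The fallback uses known chemistry, sets out from 3 and comes back at 6.
- O-Propargylation of 3 (NaH, propargyl bromide, THF) gives the epoxy propargyl ether F1.
- Stoichiometric Cp2TiCl (Cp2TiCl2, Zn, THF, rt) effects the established 5-exo-dig epoxide–alkyne radical cyclisation to the 4-methylenetetrahydrofuran alcohol F2.
- TBSCl and imidazole give the silyl ether F3.
- 9-BBN-H adds to the exocyclic alkene from the face opposite the C3 arm and gives the 3,4-cis B-alkyl borane F4.
- F4 is coupled in the same flask with 5 in a B-alkyl Suzuki–Miyaura reaction (PdCl2(dppf), Cs2CO3, DMF/H2O, 50 °C) to the silyl-protected lignan F5.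
- TBAF in THF then gives 6.

Step 3.
- What may go wrong: Payne migration of the epoxide within the alkoxide, followed by alkylation at the wrong oxygen or by opening of the epoxide.
- The fallback avoids any standing alkoxide, sets out from 3 and comes back at 4.
- Acylation with allyl chloroformate (pyridine, CH2Cl2, 0 °C) gives the allyl carbonate F6.
- Pd(PPh3)4 in THF at 60 °C then brings about decarboxylative O-allylation through a π-allyl palladium alkoxide ion pair that collapses to 4.

Step 2.
- What may go wrong: a monosubstituted alkene may epoxidise slowly. The rate difference between the enantiomers may be too small. The Lewis acid may ionise the electron-rich benzylic alcohol or open the epoxy alcohol.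
- The fallback separates resolution from oxidation, sets out from 2 and comes back at 3.
- Acylative enzymatic resolution (Amano lipase PS, vinyl acetate, MTBE, rt) leaves the (S)-alcohol F7 and turns the other enantiomer into the (R)-acetate F8, which is removed by chromatography.
- Hydroxyl-directed epoxidation of F7 (VO(acac)2, t-BuOOH, CH2Cl2, 0 °C) should favour erythro product 3 over the threo epoxy alcohol F9, which is also removed by chromatography.

Further compounds
F1 | step 4 | (S)-2-[(R)-(3,4-dimethoxyphenyl)(prop-2-yn-1-yloxy)methyl]oxirane | C#CCO[C@@H]([C@@H]1CO1)c1ccc(OC)c(OC)c1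
F2 | step 4 | [(2S,3R)-2-(3,4-dimethoxyphenyl)-4-methylenetetrahydrofuran-3-yl]methanol | OC[C@H]1C(=C)CO[C@@H]1c1ccc(OC)c(OC)c1
F3 | step 4 | tert-butyldimethylsilyl ether of F2 | CC(C)(C)[Si](C)(C)OC[C@H]1C(=C)CO[C@@H]1c1ccc(OC)c(OC)c1
F4 | step 4 | 3,4-cis B-alkyl-9-borabicyclo[3.3.1]nonane from hydroboration of F3 | CC(C)(C)[Si](C)(C)OC[C@H]1[C@@H](CB2C3CCCC2CCC3)CO[C@@H]1c1ccc(OC)c(OC)c1
F5 | step 4 | tert-butyldimethylsilyl ether of 6 | CC(C)(C)[Si](C)(C)OC[C@H]1[C@@H](Cc2ccc(OC)c(OC)c2)CO[C@@H]1c1ccc(OC)c(OC)c1
F6 | step 3 | allyl (R)-(3,4-dimethoxyphenyl)[(S)-oxiran-2-yl]methyl carbonate | C=CCOC(=O)O[C@@H]([C@@H]1CO1)c1ccc(OC)c(OC)c1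
F7 | step 2 | (S)-1-(3,4-dimethoxyphenyl)prop-2-en-1-ol | O[C@@H](C=C)c1ccc(OC)c(OC)c1
F8 | step 2 | (R)-1-(3,4-dimethoxyphenyl)prop-2-en-1-yl acetate | CC(=O)O[C@H](C=C)c1ccc(OC)c(OC)c1
F9 | step 2 | (R)-(3,4-dimethoxyphenyl)[(R)-oxiran-2-yl]methanol (threo epimer of 3) | O[C@@H]([C@H]1CO1)c1ccc(OC)c(OC)c1
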